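Count turnovers.

| flask | substrate | remark | time |
|---|---|---|---|
| Tuesday's | 1.3 M | run made earlier |  |
| Wednesday's | 3 M | run made earlier |  |
| birch | 2.0 M |  | 20 h |
| larch | 2.0 M |  | 50 h |
| oak | 2.0 M |  | 30 h |

| run | time / h | intermediate B / % | side product / % | target / % | substrate / % | intermediate C / % |
|---|---|---|---|---|---|---|
| Tuesday's | 1.50 | 0.2 | 2.8 | 0.4 | 83.9 | 0 |
| Tuesday's | 2.50 | 3.4 | 4.6 | 0 | 74.5 | 0 |
| Tuesday's | 4.00 | 6.1 | 7.5 | 0.7 | 63.4 | 1.5 |
| Tuesday's | 6.00 | 7.4 | 15.0 | 0.1 | 51.7 | 1.3 |
| Tuesday's | 8.00 | 10.4 | 18.9 | 0.4 | 43.1 | 0.2 |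
| Tuesday's | 12.0 | 10.9 | 28.4 | 0 | 30.5 | 1.4 |
| Tuesday's | 20.0 | 14.5 | 37.8 | 1.1 | 13.2 | 5.6 |
| Wednesday's | 1.50 | 2.7 | 1.5 | 0 | 77.6 | 0.2 |
| Wednesday's | 2.50 | 3.6 | 3.9 | 1.2 | 68.8 | 0.6 |
| Wednesday's | 4.00 | 5.5 | 9.3 | 1.3 | 55.5 | 0 |
| Wednesday's | 6.00 | 7.3 | 13.0 | 0.8 | 46.4 | 0.6 |
| Wednesday's | 8.00 | 9.2 | 17.4 | 0.3 | 35.7 | 0.2 |
| Wednesday's | 12.0 | 13.3 | 24.4 | 0 | 23.0 | 1.7 |
| Wednesday's | 20.0 | 12.2 | 31.3 | 1.7 | 11.0 | 3.0 |

(each reading ± 1 percentage point)

- the earlier runs were read with a standard deviation of 1 percentage point

* which of these there is most of at the end, counted by the substrate in it, birch (side product / intermediate B / target / intermediate C / substrate)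
* which of these there is most of at the end, counted by the substrate in it, larch (side product / intermediate B / target / intermediate C / substrate)
* which of these there is most of at the end, counted by the substrate in it, oak (side product / intermediate B / target / intermediate C / substrate)
* final amount of the leader among these, as a percentage of the substrate charged, in birch
* final amount of the leader among these, as a percentage of the substrate charged, in larch
* final amount of the leader among these, as a percentage of the substrate charged, in oak

I ran the flask in slow motion from the two earlier runs. In the first instants, to 1.50 h, the substrate's first-order rate constant read 0.117 h⁻¹ on Tuesday's run and 0.169 h⁻¹ on Wednesday's, so the heavier charge started faster. Later the two runs read alike. From 8.00 h to 20.0 h, Tuesday's substrate gave 0.0986 h⁻¹ and Wednesday's 0.0981 h⁻¹. I carried one quantity forward: the turnover count, this late rate constant times the elapsed time. On that late stretch each turnover cut the substrate by a factor of e. Birch gets 1.97, oak 2.96 and larch 4.93.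

In the middle, at 12.0 h, side product read 28.4% on Tuesday's run and 24.4% on Wednesday's, and intermediate B 10.9% and 13.3%. Target read 0% in both, inside the scatter.

Near the end, at 20.0 h, intermediate C read 5.6% on Tuesday's run and 3.0% on Wednesday's. Tuesday's side product, 37.8%, exceeded the other listed species together, and each of its readings on that run stood above the one before. So I expected it to lead in birch, oak and larch.

Its share of substrate spent (the selectivity) read 39.4% at that time as the mean of the two runs, whose substrate readings had a mean of 12.1%. Counting turnovers on from there, I reckoned 34.6% for birch, 37.6% for oak and 39.1% for larch.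

The forecast also named side product for each flask, with 34.5% for birch, 38.5% for oak and 41% for larch, its oak and larch figures above mine. It said: “Side product should lead throughout, assuming the slow downstream chain does not overtake it”.

The flasks gave side product at 35.0% in birch, side product at 39.7% in oak and side product at 42.5% in larch, as the forecast said and within its tolerance.

    substrate → intermediate A (k = 0.0803 h⁻¹)
    intermediate A → intermediate B (k = 0.174 h⁻¹)
    intermediate B → intermediate C (k = 0.0295 h⁻¹)
    intermediate C → target (k = 0.0286 h⁻¹)
    intermediate A → side product (k = 0.325 h⁻¹)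
    2 substrate → homo dimer (k = 0.0148 M⁻¹ h⁻¹)
    intermediate A → decomposed reagent (k = 0.0644 h⁻¹)

Larch, after 4.93 turnovers by my count, held 1.05% of substrate. The neighbour flask, larch's charge read at 12 h, held 26% of substrate, and counting on from that reading to 50 h gives 0.618%, less than larch held. Larch was not at rest. Left until 500 h, its side product moved from 42.5% to 43.2%, while intermediates B and C, at 7.74% and 8.07%, fell to 0% and 0%, and target climbed from 6.96% to 23.1%.

The runs come from a simulation with made-up constants; the scatter is artificial.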